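The 3.0 min allowed is longer than the 25.0 s in which the earlier beta run lost 80.0% of its substrate, and the four new flasks differ in their charge of impurity.

the same everywhere: free catalyst 0.49 mM
- beta: substrate 6.7 mM; coupling partner 10 mM; impurity 0.012 mM; run made earlier
- ash: substrate 10 mM; coupling partner 10.0 mM; impurity 0.012 mM; time 3.0 min
- larch: substrate 10 mM; coupling partner 10.0 mM; impurity 0.040 mM; time 3.0 min
- alder: substrate 10 mM; coupling partner 10.0 mM; impurity 0.12 mM; time 3.0 min
- maple: substrate 10 mM; coupling partner 10.0 mM; impurity 0.40 mM; time 3.0 min

beta run (percent of the substrate charged)

| time / s | product / % | substrate / % |
|---|---|---|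
| 12.0 | 40 | 53 |
| 25.0 | 75 | 20 |
| 40.0 | 97 | 0 |
| 50.0 | 97 | 0 |
| 60.0 | 98 | 1 |

(each reading ± 2 percentage points)

- "hardly changes" means that all values lie within two and a half points (for a concentration: within two and a half percent of the largest)
- no earlier run changes the charge of impurity; that part of a forecast is a guess

- amount of product at the end, in percent of the substrate charged for ash, larch, alder, maple, in this order
- how the row runs (rises all the way / rises, then falls / falls all the way / falls, then rises / hardly changes)

The substrate charge of ash is 1.49 times beta's, with the same free catalyst, so at beta's pace ash has a catalyst-time of 46.6 s, meaning the seconds of the whole catalyst at work that one substrate charge takes. That is a reading with its scatter, and beta held spare coupling partner while ash holds equal charges, so the tail of ash can run slower.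

On this reckoning, a flask falls short of the plateau if it receives less catalyst-time than this. Received catalyst-time is the working share of the catalyst multiplied by time, so the 3.0 min suffices while that share stays above 25.9%. The impurity's behaviour is a guess, so take a hard case: each impurity removes one catalyst at once. Alder then keeps 75.5%, above the line, and ash and larch carry less impurity than alder. Maple keeps 18.4%, below the line, and in this case would end near 71.1% of its charge. But catalyst lost steadily over a span still gives half its share during that span, so maple receives enough if binding takes longer than 33.3 s. The estimate here is a flat row near beta's plateau reading of 97%, with maple the point at risk.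

The forecast reads 97%, 97%, 96% and 75%, so its row falls all the way. Its ground is “My best guess is a poison that binds catalyst one-to-one”. It parts from the estimate here at maple.

The flasks give 95.7%, 95.9%, 96.5% and 96.7%: the row hardly changes.

    coupling partner + free catalyst ⇌ catalyst intermediate A (K = 1100 L mol⁻¹, k = 1800 L mol⁻¹ s⁻¹)
    substrate + catalyst intermediate A → catalyst intermediate B (k = 2600 L mol⁻¹ s⁻¹)
    catalyst intermediate B ⇌ free catalyst + product (K = 0.00220 M, k = 0.490 s⁻¹)
    free catalyst + impurity → spent catalyst (k = 1000 L mol⁻¹ s⁻¹)

Over the first 1.50 min in maple, substrate fell to 8.62% and product rose to 90.1% while impurity was still turning free catalyst into spent catalyst, with 17.5% of the impurity left at a time longer than 33.3 s. By then 67.3% of maple's catalyst was spent and 26.6% sat as catalyst intermediate B, the resting state, and a straight fall to that point, taken as a rough estimate, would give 59.7 s of catalyst-time, more than 46.6 s. Alder, with 24.5% of its catalyst spent at 3.00 min, had 136 s of unspent catalyst-time by that share, more than 46.6 s, and held 96.5% product.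

(All runs stem from a simulated flask on assumed constants.)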